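## Retrosynthetic overview

1. Target 19 ⇐ Δ7 olefin 18 by a last-step Schenck ene reaction (C8–OOH, 6E olefin); C17 ⇐ lactone enolate methylation; C1–H ⇐ conjugate reduction of unsaturated δ-lactone 15.
2. δ-Lactone ⇐ 6-exo opening of the C3–C4 oxirane by a (Z)-carboxylate held on C1, with inversion at C3 (13 → 15).
3. 14-Membered carbocycle ⇐ key step: closure of C14–C1 by copper-catalysed syn-addition of a B-alkyl-9-BBN to a tethered ynoate (11 → 13), in place of olefin metathesis at C6=C7, NHK coupling or sulfone alkylation.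
4. Ynoate 11 ⇐ (2E,6E)-farnesyl acetate 1 (C2–C13, C18–C20): SeO2 oxidation, two Sharpless epoxidations with L-(+)-DET, methylenation (C14), acetylide and chloroformate (C1, C15, C16).
5. Ring order: oxirane C11–C12, oxirane C3–C4, carbocycle, δ-lactone; the acetate of 1 is the only protecting group.

Assumption: C-numbers are cembrane positions of the target (ring C1–C14; C15 lactone α-carbon, C16 lactone carbonyl, C17 α-methyl; C18, C19, C20 the methyls on C4, C8, C12), and commercial (2E,6E)-farnesyl acetate is isomerically pure.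

## Route

Step 1
Reactants: 1 (2E,6E)-farnesyl acetate
Product: 2 all-E 12-hydroxyfarnesyl acetate
Conditions: SeO2 (0.3 equiv), t-BuOOH (3 equiv), salicylic acid (0.1 equiv), CH2Cl2, 0 °C to rt
Reagents that add atoms: tert-butyl hydroperoxide, CC(C)(C)OO (its oxygen is relayed through catalytic SeO2, O=[Se]=O)
Why: Sharpless–Umbreit allylic oxidation (ene reaction then [2,3]-shift) selects the (E)-methyl of the terminal trisubstituted olefin and gives the (10E)-allylic alcohol, the acetate-bearing olefin being deactivated.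

Step 2
Reactants: 2 all-E 12-hydroxyfarnesyl acetate
Product: 3 (11S,12S)-epoxy alcohol acetate
Conditions: Ti(OiPr)4 (10 mol%), L-(+)-diethyl tartrate (12 mol%), t-BuOOH (2 equiv), 4 Å MS, CH2Cl2, −20 °C
Reagents that add atoms: tert-butyl hydroperoxide, CC(C)(C)OO
Why: Katsuki–Sharpless asymmetric epoxidation touches only the allylic alcohol olefin and, with L-(+)-DET, delivers oxygen to the face that gives the (11S,12S)-oxirane, the sense established for (E)-2-methylalk-2-en-1-ols.

Step 3
Reactants: 3 (11S,12S)-epoxy alcohol acetate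
Product: 4 epoxy aldehyde acetate
Conditions: TEMPO (10 mol%), PhI(OAc)2 (1.2 equiv), CH2Cl2, rt
Reagents that add atoms: none
Why: Oxoammonium (TEMPO/PhI(OAc)2) oxidation stops at the aldehyde, which has a quaternary α-carbon and cannot epimerise, and leaves olefins, acetate and oxirane alone.

Step 4
Reactants: 4 epoxy aldehyde acetate
Product: 5 vinyl oxirane acetate
Conditions: Ph3PCH3Br (1.2 equiv), KN(SiMe3)2 (1.15 equiv), THF, −78 to 0 °C
Reagents that add atoms: methyltriphenylphosphonium bromide, C[P+](c1ccccc1)(c1ccccc1)c1ccccc1.[Br-] (its CH2, through the ylide)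
Why: Wittig methylenation of the non-enolisable α-epoxy aldehyde installs C14 as a vinyl group, with the acetate surviving a slight excess of ylide at low temperature.

Step 5
Reactants: 5 vinyl oxirane acetate
Product: 6 vinyl oxirane allylic alcohol
Conditions: K2CO3 (0.2 equiv), MeOH, 0 °C to rt
Reagents that add atoms: none
Why: Base-catalysed transesterification (Zemplén-type methanolysis) frees the second allylic alcohol, and the vinyl oxirane is inert to K2CO3 in MeOH.

Step 6
Reactants: 6 vinyl oxirane allylic alcohol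
Product: 7 bis-oxirane alcohol
Conditions: Ti(OiPr)4 (10 mol%), L-(+)-diethyl tartrate (12 mol%), t-BuOOH (2 equiv), 4 Å MS, CH2Cl2, −20 °C
Reagents that add atoms: tert-butyl hydroperoxide, CC(C)(C)OO
Why: A second Katsuki–Sharpless epoxidation reacts only at the allylic alcohol olefin and, with L-(+)-DET, gives the (3S,4S)-oxirane, as geraniol and farnesol give their (2S,3S)-epoxides.

Step 7
Reactants: 7 bis-oxirane alcohol
Product: 9 bis-oxirane enyne, via epoxy triflate 8 (not isolated)
Conditions: Tf2O (1.1 equiv), 2,6-lutidine (1.3 equiv), CH2Cl2, −78 °C; then LiC≡CH (3 equiv, from HC≡CH and n-BuLi), THF/DMPU, −78 to −20 °C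
Reagents that add atoms: acetylene, C#C (delivered as lithium acetylide, [Li+].[C-]#C)
Why: O-triflation followed by SN2 alkynylation at the primary carbon is much faster than opening of the trisubstituted oxiranes without a Lewis acid, so C1 and C15 are added with all four stereocentres untouched.

Step 8
Reactants: 9 bis-oxirane enyne
Product: 11 bis-oxirane ynoate, via lithium acetylide 10 (not isolated)
Conditions: n-BuLi (1.05 equiv), THF, −78 °C; then ClCO2Me (1.5 equiv), −78 to 0 °C
Reagents that add atoms: methyl chloroformate, COC(=O)Cl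
Why: Deprotonation of the terminal alkyne and C-acylation of the acetylide with a chloroformate gives the ynoate acceptor (C16) without affecting any stereocentre.

Step 9
Reactants: 11 bis-oxirane ynoate
Product: 13 macrocyclic (Z)-enoate, via B-alkyl-9-BBN borane 12 (not isolated)
Conditions: 9-BBN-H (1.1 equiv), THF, 0 °C to rt; then syringe-pump addition to CuOAc (20 mol%), P(OPh)3 (40 mol%), t-BuOK (20 mol%), t-BuOH (3 equiv), 1,4-dioxane, 40 °C, 2 mM
Reagents that add atoms: none
Why: Proposed new method: 9-BBN-H hydroborates only the monosubstituted vinyl group, the resulting tert-butoxyborate transmetalates to an alkylcopper (monovalent copper) that syn-carbocuprates the tethered ynoate in a 14-exo-dig sense, and t-BuOH protonates the alkenylcopper, so C14 and H end cis and the C2 arm ends cis to CO2Me (Z); the closest known reaction is the intermolecular copper-catalysed conjugate addition (syn-hydroalkylation) of alkyl-9-BBN reagents to alkynoates, run here at high dilution as a macrocyclization.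

Step 10
Reactants: 13 macrocyclic (Z)-enoate
Product: 15 unsaturated hydroxy δ-lactone, via potassium carboxylate 14 (not isolated)
Conditions: KOSiMe3 (1.2 equiv), THF, rt; then DMF, 60 °C; aq. NH4Cl
Reagents that add atoms: potassium trimethylsilanolate, C[Si](C)(C)[O-].[K+] (supplies one carboxyl oxygen; the OMe leaves as MeOSiMe3)
Why: Silanolate ester cleavage gives the (Z)-carboxylate, which opens the C3–C4 oxirane by 6-exo-tet SN2 attack at the less substituted C3 (inversion, 3S to 3R) and frees the C4 tertiary alcohol with retention (4S), while the C11–C12 oxirane is out of reach because C14 is trans to the carboxylate.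

Step 11
Reactants: 15 unsaturated hydroxy δ-lactone
Product: 16 saturated hydroxy δ-lactone
Conditions: Cu(OAc)2·H2O (5 mol%), 1,2-bis(diphenylphosphino)benzene (5 mol%), (EtO)2MeSiH (2 equiv), t-BuOH (2 equiv), toluene, rt
Reagents that add atoms: none
Why: CuH conjugate reduction adds hydride axially to C1 of the half-chair enoate, anti to the pseudo-equatorial C3 substituent, so the C14 arm becomes equatorial and cis to C4 (1R), as in cis-selective reductions of 4,6-disubstituted dihydropyranones; the isolated olefin and oxirane do not react.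

Step 12
Reactants: 16 saturated hydroxy δ-lactone
Product: 18 α-methyl lactone, via dilithium enolate 17 (not isolated)
Conditions: LiN(iPr)2 (2.2 equiv), THF, −78 °C; then MeI (3 equiv), −78 to −40 °C; aq. NH4Cl
Reagents that add atoms: iodomethane, CI
Why: Kinetic enolate alkylation (C4–OH carried as its alkoxide) occurs anti to the adjacent C1 substituent and gives the trans, all-equatorial 15S methyl lactone, which is also the thermodynamic epimer.

Step 13
Reactants: 18 α-methyl lactone
Product: 19 target hydroperoxide CNP0297487.3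
Conditions: O2, tetraphenylporphyrin (0.5 mol%), white LED, CH2Cl2, −20 °C
Reagents that add atoms: dioxygen, O=O
Why: In the Schenck ene reaction singlet oxygen bonds to C8 while a C6–H on the more crowded side of the (E)-trisubstituted olefin is abstracted suprafacially, giving the tertiary allylic hydroperoxide and the new 6E olefin, and attack on the exposed outer face of the macrocyclic olefin is expected to set 8R (substrate control, the likely biogenetic path).

## Compound list

1 | (2E,6E)-3,7,11-trimethyldodeca-2,6,10-trien-1-yl acetate (farnesyl acetate) | CC(C)=CCC/C(C)=C/CC/C(C)=C/COC(C)=O | starting material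
2 | (2E,6E,10E)-12-hydroxy-3,7,11-trimethyldodeca-2,6,10-trien-1-yl acetate | OC/C(C)=C/CC/C(C)=C/CC/C(C)=C/COC(C)=O | intermediate
3 | (2E,6E)-9-[(2S,3S)-3-(hydroxymethyl)-3-methyloxiran-2-yl]-3,7-dimethylnona-2,6-dien-1-yl acetate | OC[C@]1(C)O[C@H]1CC/C(C)=C/CC/C(C)=C/COC(C)=O | intermediate
4 | (2E,6E)-9-[(2S,3R)-3-formyl-3-methyloxiran-2-yl]-3,7-dimethylnona-2,6-dien-1-yl acetate | O=C[C@]1(C)O[C@H]1CC/C(C)=C/CC/C(C)=C/COC(C)=O | intermediate
5 | (2E,6E)-9-[(2S,3S)-3-ethenyl-3-methyloxiran-2-yl]-3,7-dimethylnona-2,6-dien-1-yl acetate | C=C[C@]1(C)O[C@H]1CC/C(C)=C/CC/C(C)=C/COC(C)=O | intermediate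
6 | (2E,6E)-9-[(2S,3S)-3-ethenyl-3-methyloxiran-2-yl]-3,7-dimethylnona-2,6-dien-1-ol | C=C[C@]1(C)O[C@H]1CC/C(C)=C/CC/C(C)=C/CO | intermediate
7 | [(2S,3S)-3-{(3E)-6-[(2S,3S)-3-ethenyl-3-methyloxiran-2-yl]-4-methylhex-3-en-1-yl}-3-methyloxiran-2-yl]methanol | C=C[C@]1(C)O[C@H]1CC/C(C)=C/CC[C@]1(C)O[C@H]1CO | intermediate
8 | trifluoromethanesulfonate ester of 7 (same configuration) | C=C[C@]1(C)O[C@H]1CC/C(C)=C/CC[C@]1(C)O[C@H]1COS(=O)(=O)C(F)(F)F | intermediate
9 | (2S,3S)-2-{(3E)-6-[(2S,3S)-3-ethenyl-3-methyloxiran-2-yl]-4-methylhex-3-en-1-yl}-2-methyl-3-(prop-2-yn-1-yl)oxirane | C=C[C@]1(C)O[C@H]1CC/C(C)=C/CC[C@]1(C)O[C@H]1CC#C | intermediate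
10 | lithium alkynide of 9 | C=C[C@]1(C)O[C@H]1CC/C(C)=C/CC[C@]1(C)O[C@H]1CC#[C-].[Li+] | intermediate
11 | methyl 4-[(2S,3S)-3-{(3E)-6-[(2S,3S)-3-ethenyl-3-methyloxiran-2-yl]-4-methylhex-3-en-1-yl}-3-methyloxiran-2-yl]but-2-ynoate | C=C[C@]1(C)O[C@H]1CC/C(C)=C/CC[C@]1(C)O[C@H]1CC#CC(=O)OC | intermediate
12 | methyl 4-[(2S,3S)-3-{(3E)-6-[(2S,3S)-3-[2-(9-borabicyclo[3.3.1]nonan-9-yl)ethyl]-3-methyloxiran-2-yl]-4-methylhex-3-en-1-yl}-3-methyloxiran-2-yl]but-2-ynoate | C1CCC2CCCC1B2CC[C@]1(C)O[C@H]1CC/C(C)=C/CC[C@]1(C)O[C@H]1CC#CC(=O)OC | intermediate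
13 | methyl (2Z)-2-[(3S,4S,7E,11S,12S)-3,4:11,12-diepoxy-4,8,12-trimethylcyclotetradec-7-en-1-ylidene]acetate (ring positions = cembrane positions) | C1C[C@]2(C)O[C@H]2CC/C(C)=C/CC[C@]2(C)O[C@H]2C/C1=C\C(=O)OC | intermediate
14 | potassium salt of the acid corresponding to 13 | C1C[C@]2(C)O[C@H]2CC/C(C)=C/CC[C@]2(C)O[C@H]2C/C1=C\C(=O)[O-].[K+] | intermediate
15 | (3R,4S,7E,11S,12S)-11,12-epoxy-4-hydroxy-17-norcembra-1(15),7-dien-16,3-olide (α,β-unsaturated δ-lactone, O on C3, free tertiary OH on C4) | O=C1O[C@@H]2CC(=C1)CC[C@]1(C)O[C@H]1CC/C(C)=C/CC[C@]2(C)O | intermediate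
16 | (1R,3R,4S,7E,11S,12S)-11,12-epoxy-4-hydroxy-17-norcembr-7-en-16,3-olide | O=C1O[C@@H]2C[C@H](C1)CC[C@]1(C)O[C@H]1CC/C(C)=C/CC[C@]2(C)O | intermediate
17 | dilithium salt of 16 (C4 alkoxide, C15=C16 lactone enolate) | [O-]C1O[C@@H]2C[C@H](C=1)CC[C@]1(C)O[C@H]1CC/C(C)=C/CC[C@]2(C)[O-].[Li+].[Li+] | intermediate
18 | (1R,3R,4S,7E,11S,12S,15S)-11,12-epoxy-4-hydroxycembr-7-en-16,3-olide | C[C@@H]1C(=O)O[C@@H]2C[C@H]1CC[C@]1(C)O[C@H]1CC/C(C)=C/CC[C@]2(C)O | intermediate
19 | (1R,3R,4S,6E,8R,11S,12S,15S)-11,12-epoxy-8-hydroperoxy-4-hydroxycembr-6-en-16,3-olide (CNP0297487.3) | C[C@@H]1C(=O)O[C@@H]2C[C@H]1CC[C@]1(C)O[C@H]1CC[C@@](C)(OO)/C=C/C[C@]2(C)O | target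

## Step count and risk

Total step count: 13. Longest linear sequence: 13 steps (fully linear from 1).

Three steps most likely to fail:

Step 9 (macrocyclization). The risks are intermolecular addition and alkoxide-induced γ-deprotonation of the ynoate next to the oxirane. The fallback sets out from 11 and comes back at 13. Syn-stannylcupration of 11 (Me3SnCu·SMe2 from Me3SnLi and CuBr·SMe2, THF, MeOH, −78 °C) gives the (E)-β-trimethylstannyl enoate F1. I2 (CH2Cl2, 0 °C) exchanges tin for iodine with retention and gives the (E)-β-iodo enoate F2. 9-BBN-H then hydroborates the vinyl oxirane to the B-alkyl borane F3. A B-alkyl Suzuki–Miyaura macrocyclization (PdCl2(dppf), AsPh3, Cs2CO3, DMF/THF/H2O, 2 mM, rt) joins C14 to C1 with retention of olefin geometry and gives 13.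

Step 11 (facial selectivity of hydride addition in the bridged lactone). The fallback sets out from 13 and comes back at 16. KOSiMe3 (THF, rt) and a cold pH 5 quench give the free (Z)-acid F4. Carboxylate-directed asymmetric hydrogenation (Ru(OAc)2(BINAP), H2 50 bar, MeOH) reduces only the acrylic olefin and sets C1 under catalyst control, giving the saturated (1R)-epoxy acid F5. The BINAP antipode that gives 1R is not predicted here and would be fixed in a small screen; both are commercial. The cesium salt of F5 (Cs2CO3, DMF, 60 °C) closes the δ-lactone by the same 6-exo oxirane opening and gives 16.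

Step 13 (regiochemistry and face selectivity of the ene reaction). Competing C19–H abstraction would give the 7-hydroperoxy-8(19)-ene, and the 8R outcome is an expectation, not a certainty.

## Further compounds

F1 | step 9 | methyl (2E)-4-[(2S,3S)-3-{(3E)-6-[(2S,3S)-3-ethenyl-3-methyloxiran-2-yl]-4-methylhex-3-en-1-yl}-3-methyloxiran-2-yl]-3-(trimethylstannyl)but-2-enoate | C=C[C@]1(C)O[C@H]1CC/C(C)=C/CC[C@]1(C)O[C@H]1C/C([Sn](C)(C)C)=C\C(=O)OC
F2 | step 9 | methyl (2E)-4-[(2S,3S)-3-{(3E)-6-[(2S,3S)-3-ethenyl-3-methyloxiran-2-yl]-4-methylhex-3-en-1-yl}-3-methyloxiran-2-yl]-3-iodobut-2-enoate | C=C[C@]1(C)O[C@H]1CC/C(C)=C/CC[C@]1(C)O[C@H]1C/C(I)=C\C(=O)OC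
F3 | step 9 | B-alkyl-9-BBN borane from hydroboration of the vinyl group of F2 | C1CCC2CCCC1B2CC[C@]1(C)O[C@H]1CC/C(C)=C/CC[C@]1(C)O[C@H]1C/C(I)=C\C(=O)OC
F4 | step 11 | (2Z)-2-[(3S,4S,7E,11S,12S)-3,4:11,12-diepoxy-4,8,12-trimethylcyclotetradec-7-en-1-ylidene]acetic acid | C1C[C@]2(C)O[C@H]2CC/C(C)=C/CC[C@]2(C)O[C@H]2C/C1=C\C(=O)O
F5 | step 11 | 2-[(1R,3S,4S,7E,11S,12S)-3,4:11,12-diepoxy-4,8,12-trimethylcyclotetradec-7-en-1-yl]acetic acid | C1C[C@]2(C)O[C@H]2CC/C(C)=C/CC[C@]2(C)O[C@H]2C[C@@H]1CC(=O)O
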